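The benzene ring (C1 pentadecyl, C2 acetoxy, C3 methoxy, C5 hydroxyl) is cut at C2–C3 and C1–C6. The meta-related oxygens on C3 and C5 mark C3–C6 as a 1,1-dimethoxy-3-silyloxybutadiene. The adjacent C1/C2 pair is the alkyne of nonadec-3-yn-2-one, whose acetyl group is a masked C2 acetate. One thermal [4+2] cycloaddition followed by loss of methanol builds the tetrasubstituted arene with every substituent in place. The diene carries a robust tert-butyldimethylsilyl group, so the C5 oxygen emerges already protected for the Baeyer–Villiger oxidation. Buffered fluoride then frees the phenol.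

Key step: step 5

Assumption: heptadec-1-yne is taken as a catalogue chemical, and since the target has no stereocentre the SMILES strings carry no stereodescriptors.

Step 1
Reactants: 1 1,1-dichloroethene; 2 acetyl chloride
Product: 4 4,4-dichlorobut-3-en-2-one, via 4,4,4-trichlorobutan-2-one 3 (not isolated)
Conditions: AlCl3 (1.1 equiv), CH2Cl2, 0 °C to rt; ice/aq HCl; distillation under reduced pressure (−HCl)
Reagents that add atoms: none
Why: Friedel–Crafts-type acylation of an alkene, in which the acylium ion from 2 and AlCl3 attacks the CH2 terminus of 1, chloride capture gives 3, and its acidic α-hydrogens allow thermal β-elimination of HCl to the conjugated dichlorovinyl ketone.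

Step 2
Reactants: 4 4,4-dichlorobut-3-en-2-one
Product: 5 4,4-dimethoxybut-3-en-2-one
Conditions: NaOMe (2.1 equiv), MeOH, 0 °C to rt; distillation
Reagents that add atoms: sodium methoxide, [Na+].[O-]C
Why: Both β-chlorides behave as vinylogous acid chlorides and are replaced by methoxide through two conjugate addition–elimination events (nucleophilic vinylic substitution).

Step 3
Reactants: 5 4,4-dimethoxybut-3-en-2-one
Product: 6 tert-butyl[(4,4-dimethoxybuta-1,3-dien-2-yl)oxy]dimethylsilane (3-silyloxy-1,1-dimethoxybuta-1,3-diene)
Conditions: TBSOTf, Et3N, Et2O, 0 °C to rt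
Reagents that add atoms: tert-butyldimethylsilyl trifluoromethanesulfonate, CC(C)(C)[Si](C)(C)OS(=O)(=O)C(F)(F)F
Why: Soft enolisation (silyl enol ether formation), in which the silyl triflate activates the carbonyl oxygen of the push–pull enone and Et3N removes a proton from the only enolisable position, the methyl group, to give the 2-silyloxydiene.

Step 4
Reactants: 7 heptadec-1-yne; 8 N-methoxy-N-methylacetamide
Product: 11 nonadec-3-yn-2-one, via lithium heptadec-1-yn-1-ide 9 (not isolated), via lithium 2-[methoxy(methyl)amino]nonadec-3-yn-2-olate 10 (not isolated)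
Conditions: n-BuLi, THF, −78 °C; 8, −78 to 0 °C; poured into cold 1 M HCl
Reagents that add atoms: none
Why: Weinreb ketone synthesis, in which acetylide 9 adds once to amide 8, chelate 10 holds until the quench, and the inverse acidic quench keeps the liberated N,O-dimethylhydroxylamine protonated so that it cannot add to the ynone.

Step 5
Reactants: 6 tert-butyl[(4,4-dimethoxybuta-1,3-dien-2-yl)oxy]dimethylsilane; 11 nonadec-3-yn-2-one
Product: 13 1-{4-[(tert-butyldimethylsilyl)oxy]-2-methoxy-6-pentadecylphenyl}ethan-1-one, via cyclohexa-1,4-diene cycloadduct 12 (not isolated)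
Conditions: 6 (2.5 equiv), toluene, 4 Å MS, 120 °C, sealed tube; then SiO2, CH2Cl2, rt
Reagents that add atoms: none
Why: This is a normal-electron-demand Diels–Alder benzannulation of a 1,1,3-trioxygenated silyloxydiene with an acetylenic ketone, a reaction type established for β-alkyl ynoates and ynones. The cycloaddition is concerted but strongly asynchronous: the CH2 terminus of 6, towards which all three oxygen donors push electron density, bonds first to the β-carbon of 11 (C6–C1), and the ketene acetal carbon then closes onto the α-carbon (C3–C2). The six-membered carbocycle is closed intermolecularly by suprafacial [4+2] union of the four diene carbons with the two alkyne carbons, which gives cyclohexa-1,4-diene 12. Compound 12 has a doubly allylic ketal opposite a doubly allylic CH2 group and aromatises by 1,4-loss of methanol on heating or on silica gel, while the tert-butyldimethylsilyl ether should survive the liberated methanol and the chromatography. No stereocentre is formed; the only selectivity needed is regiochemical, and it is secured by the matched polarisation of diene and ynone, which the β-pentadecyl chain can slow but not reverse. Lewis acids are left out on purpose, because they would favour a stepwise Mukaiyama–Michael path or attack at the carbonyl group.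

Step 6
Reactants: 13 1-{4-[(tert-butyldimethylsilyl)oxy]-2-methoxy-6-pentadecylphenyl}ethan-1-one
Product: 15 4-[(tert-butyldimethylsilyl)oxy]-2-methoxy-6-pentadecylphenyl acetate, via Criegee adduct 14 (not isolated)
Conditions: mCPBA (2.5 equiv), TFA (cat.), CH2Cl2, 0 °C to rt, dark
Reagents that add atoms: 3-chloroperoxybenzoic acid, O=C(OO)c1cccc(Cl)c1
Why: Baeyer–Villiger oxidation, in which the peracid adds to the ketone twisted out of conjugation by its two ortho groups and the electron-rich aryl group of 14 (ortho-methoxy, para-silyloxy) migrates far faster than methyl, so oxygen is inserted only between C2 and the acetyl carbon.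

Step 7
Reactants: 15 4-[(tert-butyldimethylsilyl)oxy]-2-methoxy-6-pentadecylphenyl acetate
Product: 16 4-hydroxy-2-methoxy-6-pentadecylphenyl acetate (target)
Conditions: Bu4NF/AcOH (1:1), THF, 0 °C
Reagents that add atoms: none
Why: Fluoride-induced cleavage of an aryl silyl ether driven by Si–F bond formation, with acetic acid protonating the phenoxide as it forms so that the aryl acetate is neither hydrolysed nor passed between molecules.

Compound list
1 | 1,1-dichloroethene | C=C(Cl)Cl | starting material
2 | acetyl chloride | CC(Cl)=O | starting material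
3 | 4,4,4-trichlorobutan-2-one | CC(=O)CC(Cl)(Cl)Cl | intermediate
4 | 4,4-dichlorobut-3-en-2-one | CC(=O)C=C(Cl)Cl | intermediate
5 | 4,4-dimethoxybut-3-en-2-one | CC(=O)C=C(OC)OC | intermediate
6 | tert-butyl[(4,4-dimethoxybuta-1,3-dien-2-yl)oxy]dimethylsilane | COC(OC)=CC(=C)O[Si](C)(C)C(C)(C)C | intermediate
7 | heptadec-1-yne | CCCCCCCCCCCCCCCC#C | starting material
8 | N-methoxy-N-methylacetamide | CC(=O)N(C)OC | starting material
9 | lithium heptadec-1-yn-1-ide | CCCCCCCCCCCCCCCC#[C-].[Li+] | intermediate
10 | lithium 2-[methoxy(methyl)amino]nonadec-3-yn-2-olate | CCCCCCCCCCCCCCCC#CC(C)([O-])N(C)OC.[Li+] | intermediate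
11 | nonadec-3-yn-2-one | CCCCCCCCCCCCCCCC#CC(C)=O | intermediate
12 | 1-{4-[(tert-butyldimethylsilyl)oxy]-6,6-dimethoxy-2-pentadecylcyclohexa-1,4-dien-1-yl}ethan-1-one | CCCCCCCCCCCCCCCC1=C(C(C)=O)C(OC)(OC)C=C(O[Si](C)(C)C(C)(C)C)C1 | intermediate
13 | 1-{4-[(tert-butyldimethylsilyl)oxy]-2-methoxy-6-pentadecylphenyl}ethan-1-one | CCCCCCCCCCCCCCCc1cc(O[Si](C)(C)C(C)(C)C)cc(OC)c1C(C)=O | intermediate
14 | 1-{4-[(tert-butyldimethylsilyl)oxy]-2-methoxy-6-pentadecylphenyl}-1-hydroxyethyl 3-chlorobenzenecarboperoxoate (racemic, transient) | CCCCCCCCCCCCCCCc1cc(O[Si](C)(C)C(C)(C)C)cc(OC)c1C(C)(O)OOC(=O)c1cccc(Cl)c1 | intermediate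
15 | 4-[(tert-butyldimethylsilyl)oxy]-2-methoxy-6-pentadecylphenyl acetate | CCCCCCCCCCCCCCCc1cc(O[Si](C)(C)C(C)(C)C)cc(OC)c1OC(C)=O | intermediate
16 | 4-hydroxy-2-methoxy-6-pentadecylphenyl acetate | CCCCCCCCCCCCCCCc1cc(O)cc(OC)c1OC(C)=O | target

Total step count: 7. Longest linear sequence: 6 (steps 1, 2, 3, 5, 6, 7); step 4 is the convergent branch.

Steps most likely to fail

Step 5. The β-pentadecyl group may slow the cycloaddition so much that thermal decay and methanolysis of the diene outrun it. Part of the silyl protection may also be lost during aromatisation. The fallback functionalises a preformed ring instead of building one.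
- It sets out from acetyl chloride 2, which C-acylates purchased 5-pentadecylbenzene-1,3-diol F1 (AlCl3, nitrobenzene/1,2-dichloroethane, Friedel–Crafts/Fries conditions). Attack occurs para to one hydroxyl and ortho to the other and should give 1-(2,4-dihydroxy-6-pentadecylphenyl)ethan-1-one F2.
- The hydroxyl that is not hydrogen-bonded to the ketone is silylated selectively (TBSCl, imidazole, CH2Cl2, 0 °C) to give 1-{4-[(tert-butyldimethylsilyl)oxy]-2-hydroxy-6-pentadecylphenyl}ethan-1-one F3.
- Neutral Mitsunobu methylation of the chelated phenol (MeOH, PPh3, DIAD, THF) comes back to the route at 13.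

Step 6. Addition of the bulky peracid to a carbonyl group flanked by two ortho substituents may be too slow, so that oxidation of the electron-rich ring or acid-induced loss of the silyl ether competes. The fallback replaces carbonyl addition by a Hock-type rearrangement through a benzylic cation.
- From 13, LiAlH4 in THF gives racemic 1-{4-[(tert-butyldimethylsilyl)oxy]-2-methoxy-6-pentadecylphenyl}ethan-1-ol F4.
- H2O2 with catalytic TsOH in THF ionises the strongly stabilised benzylic position and traps it as racemic tert-butyl[4-(1-hydroperoxyethyl)-3-methoxy-5-pentadecylphenoxy]dimethylsilane F5.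
- F5 rearranges under the same acid with aryl migration to oxygen and leaves 4-[(tert-butyldimethylsilyl)oxy]-2-methoxy-6-pentadecylphenol F6.
- Acetylation (Ac2O, Et3N, DMAP, CH2Cl2) comes back to the route at 15.

Step 7. Basic fluoride or the liberated phenoxide may attack the aryl acetate and cause acetyl loss or intermolecular acetyl transfer. The fallback swaps fluoride for neutral hydrogenolysis.
- From 13, where no acetate is present yet, Bu4NF in THF gives 1-(4-hydroxy-2-methoxy-6-pentadecylphenyl)ethan-1-one F7.
- BnBr and K2CO3 in DMF give 1-[4-(benzyloxy)-2-methoxy-6-pentadecylphenyl]ethan-1-one F8.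
- Baeyer–Villiger oxidation with mCPBA gives 4-(benzyloxy)-2-methoxy-6-pentadecylphenyl acetate F9.
- H2 over Pd/C in EtOAc removes the benzyl group and comes back to the route at target 16.

Further compounds
F1 | step 5 | 5-pentadecylbenzene-1,3-diol (purchased) | CCCCCCCCCCCCCCCc1cc(O)cc(O)c1
F2 | step 5 | 1-(2,4-dihydroxy-6-pentadecylphenyl)ethan-1-one | CCCCCCCCCCCCCCCc1cc(O)cc(O)c1C(C)=O
F3 | step 5 | 1-{4-[(tert-butyldimethylsilyl)oxy]-2-hydroxy-6-pentadecylphenyl}ethan-1-one | CCCCCCCCCCCCCCCc1cc(O[Si](C)(C)C(C)(C)C)cc(O)c1C(C)=O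
F4 | step 6 | 1-{4-[(tert-butyldimethylsilyl)oxy]-2-methoxy-6-pentadecylphenyl}ethan-1-ol (racemic) | CCCCCCCCCCCCCCCc1cc(O[Si](C)(C)C(C)(C)C)cc(OC)c1C(C)O
F5 | step 6 | tert-butyl[4-(1-hydroperoxyethyl)-3-methoxy-5-pentadecylphenoxy]dimethylsilane (racemic) | CCCCCCCCCCCCCCCc1cc(O[Si](C)(C)C(C)(C)C)cc(OC)c1C(C)OO
F6 | step 6 | 4-[(tert-butyldimethylsilyl)oxy]-2-methoxy-6-pentadecylphenol | CCCCCCCCCCCCCCCc1cc(O[Si](C)(C)C(C)(C)C)cc(OC)c1O
F7 | step 7 | 1-(4-hydroxy-2-methoxy-6-pentadecylphenyl)ethan-1-one | CCCCCCCCCCCCCCCc1cc(O)cc(OC)c1C(C)=O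
F8 | step 7 | 1-[4-(benzyloxy)-2-methoxy-6-pentadecylphenyl]ethan-1-one | CCCCCCCCCCCCCCCc1cc(OCc2ccccc2)cc(OC)c1C(C)=O
F9 | step 7 | 4-(benzyloxy)-2-methoxy-6-pentadecylphenyl acetate | CCCCCCCCCCCCCCCc1cc(OCc2ccccc2)cc(OC)c1OC(C)=O
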